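**Strategy.** Everything rests on opening ring B at the C8a–C1 bond. C1 is benzylic to the syringyl ring and para to that ring's phenolic oxygen, so it can be a stabilised cation. C8a of ring A lies para to the C6 methoxy group, so it is the nucleophile, as in cyclolignan biosynthesis. In one acid-triggered Friedel–Crafts operation both epimers of a syringyl carbinol ionise to the same cation, ring B closes and C1 is set trans to C2. The precursor is a three-component adduct of (5R)-5-menthyloxybutenolide, a lithiated vanillin dithiane and O-benzylsyringaldehyde, whose lactone acetal termini later become the two acetoxymethyl groups.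

Key step: step 3

Assumption: (5R)-5-(l-menthyloxy)furan-2(5H)-one (compound 3) is taken as a purchasable chiral building block, and the product of step 2 is carried forward as the mixture of its two carbinol epimers. Target (tetralin) numbering is used for ring positions; C7'/C8' and C8 denote the carbons that become C1/C2 and C3.

Step 1
Reactants: 1 4-(benzyloxy)-3-methoxybenzaldehyde
Product: 2 2-[4-(benzyloxy)-3-methoxyphenyl]-1,3-dithiane
Conditions: propane-1,3-dithiol, BF3·OEt2 (cat.), CH2Cl2, 0 °C to rt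
Reagents that add atoms: propane-1,3-dithiol, SCCCS
Why: Lewis-acid-catalysed dithioacetalisation of an aryl aldehyde turns the formyl carbon into an acyl-anion equivalent (umpolung) while the benzyl and methyl ethers are inert.

Step 2
Reactants: 2 2-[4-(benzyloxy)-3-methoxyphenyl]-1,3-dithiane; 3 (5R)-5-[(1R,2S,5R)-menthyloxy]furan-2(5H)-one; 4 4-(benzyloxy)-3,5-dimethoxybenzaldehyde
Product: 7 aldol adduct (3S,4R,5R)-3-{[4-(benzyloxy)-3,5-dimethoxyphenyl](hydroxy)methyl}-4-{2-[4-(benzyloxy)-3-methoxyphenyl]-1,3-dithian-2-yl}-5-(menthyloxy)dihydrofuran-2(3H)-one (both carbinol epimers), via lithiated dithiane 5 (not isolated), via lithium enolate 6 (not isolated)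
Conditions: n-BuLi, THF, −78 °C; then 3, −78 °C; then 4, −78 °C; aq. NH4Cl quench at −78 °C
Reagents that add atoms: none
Why: In this tandem conjugate addition–aldol reaction on a γ-alkoxybutenolide the soft 2-aryl dithiane anion should add 1,4 to C4 anti to the C5 menthyloxy group (setting C8) and the lithium enolate should take up the aldehyde anti to the new C4 substituent (setting C8' trans), while the carbinol carbon forms as an epimer mixture that step 3 erases.

Step 3
Reactants: 7 aldol adduct (both carbinol epimers)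
Product: 9 spiro-dithiane aryltetralin lactone menthyl acetal (3'R,3a'R,9'S,9a'R)-7'-(benzyloxy)-9'-[4-(benzyloxy)-3,5-dimethoxyphenyl]-6'-methoxy-3'-(menthyloxy)-3a',9',9a'-trihydro-3'H-spiro[1,3-dithiane-2,4'-naphtho[2,3-c]furan]-1'-one, via benzylic cation 8 (not isolated)
Conditions: CF3CO2H (10 equiv), CH2Cl2, 0 °C
Reagents that add atoms: none
Why: Trifluoroacetic acid should ionise the secondary benzylic alcohol of either epimer of 7 to the same planar 4-benzyloxy-3,5-dimethoxybenzyl cation 8, an O-alkylated counterpart of the syringyl quinone methide invoked in cyclolignan biosynthesis, which the guaiacyl ring attacks through the carbon para to its methoxy group (future C8a) before losing a proton. The closest known reaction type is the acid-mediated intramolecular Friedel–Crafts alkylation (cyclodehydration) of α-(hydroxybenzyl)-β-benzyl-γ-butyrolactones to 1-aryltetralin lactones. Ring B closes in a 6-exo-trig mode at the trigonal cationic carbon (the arene π bond is endocyclic), assisted by the gem-disubstituted dithiane carbon. The new C1 stereocentre is controlled by the adjacent C2 (C8') centre: in the chair-like transition state the trans lactone holds the C2 and C3 branches pseudo-equatorial and the syringyl group takes the pseudo-equatorial position trans to the C2 carbonyl branch, giving the 1,2-trans-2,3-trans array (1S in target numbering), and because both carbinol epimers pass through one cation the step is stereoconvergent. The step needs attack para rather than ortho to the ring A methoxy group, secured by the stronger activation and lower hindrance there (the ortho site is flanked by OMe and the quaternary dithiane carbon). It also needs ring closure to outrun E1 loss of the C2 proton, secured by low temperature and the nucleophilic dialkoxyarene.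

Step 4
Reactants: 9 spiro-dithiane aryltetralin lactone menthyl acetal
Product: 10 [(2'R,3'R,4'S)-6'-(benzyloxy)-4'-[4-(benzyloxy)-3,5-dimethoxyphenyl]-7'-methoxy-3',4'-dihydro-2'H-spiro[1,3-dithiane-2,1'-naphthalene]-2',3'-diyl]dimethanol
Conditions: LiAlH4, THF, 0 °C to rt; H2O/NaOH work-up
Reagents that add atoms: none
Why: Hydride reduction of the γ-alkoxy lactone (pseudo-ester) should reduce the carbonyl and, after collapse of the hemiacetal alkoxide with loss of mentholate, the unmasked aldehyde, so both butenolide termini become CH2OH and the auxiliary is released; dithiane and benzyl ethers are inert and the diequatorial C2/C3 arrangement is the thermodynamic one.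

Step 5
Reactants: 10 spiro-dithiane dibenzyl diol
Product: 11 [(2'R,3'R,4'S)-6'-(benzyloxy)-4'-[4-(benzyloxy)-3,5-dimethoxyphenyl]-7'-methoxy-3',4'-dihydro-2'H-spiro[1,3-dithiane-2,1'-naphthalene]-2',3'-diyl]dimethanediyl diacetate
Conditions: Ac2O, pyridine, DMAP (cat.), CH2Cl2, rt
Reagents that add atoms: acetic anhydride, CC(=O)OC(C)=O
Why: DMAP-catalysed acylation of the two primary alcohols is unambiguous because both phenols are still masked as benzyl ethers.

Step 6
Reactants: 11 spiro-dithiane dibenzyl diacetate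
Product: 12 [(1S,2R,3R)-7-hydroxy-1-(4-hydroxy-3,5-dimethoxyphenyl)-6-methoxy-1,2,3,4-tetrahydronaphthalene-2,3-diyl]dimethanediyl diacetate (target)
Conditions: Raney Ni (W-2, washed neutral, excess), H2 (1 atm), THF/EtOAc, 50 °C
Reagents that add atoms: none
Why: Raney Ni hydrogenolysis (Mozingo reduction) should cleave both benzylic C–S bonds to give the C4 methylene and, under H2, both aryl benzyl ethers, while alkyl acetates, methyl ethers and the three stereocentres are untouched.

**Compound list**

1 | 4-(benzyloxy)-3-methoxybenzaldehyde | COc1cc(C=O)ccc1OCc1ccccc1 | starting material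
2 | 2-[4-(benzyloxy)-3-methoxyphenyl]-1,3-dithiane | COc1cc(C2SCCCS2)ccc1OCc1ccccc1 | intermediate
3 | (5R)-5-[(1R,2S,5R)-2-isopropyl-5-methylcyclohexyloxy]furan-2(5H)-one | O=C1C=C[C@H](O[C@@H]2C[C@H](C)CC[C@H]2C(C)C)O1 | starting material
4 | 4-(benzyloxy)-3,5-dimethoxybenzaldehyde | COc1cc(C=O)cc(OC)c1OCc1ccccc1 | starting material
5 | 2-lithio-2-[4-(benzyloxy)-3-methoxyphenyl]-1,3-dithiane | [Li]C1(c2ccc(OCc3ccccc3)c(OC)c2)SCCCS1 | intermediate
6 | lithium enolate of (4R,5R)-4-{2-[4-(benzyloxy)-3-methoxyphenyl]-1,3-dithian-2-yl}-5-(menthyloxy)dihydrofuran-2(3H)-one | CC(C)[C@@H]1CC[C@@H](C)C[C@H]1O[C@@H]2OC(O[Li])=C[C@H]2C3(c4ccc(OCc5ccccc5)c(OC)c4)SCCCS3 | intermediate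
7 | (3S,4R,5R)-3-{[4-(benzyloxy)-3,5-dimethoxyphenyl](hydroxy)methyl}-4-{2-[4-(benzyloxy)-3-methoxyphenyl]-1,3-dithian-2-yl}-5-[(1R,2S,5R)-menthyloxy]dihydrofuran-2(3H)-one, both carbinol epimers | CC(C)[C@@H]1CC[C@@H](C)C[C@H]1O[C@@H]2OC(=O)[C@H](C(O)c3cc(OC)c(OCc4ccccc4)c(OC)c3)[C@H]2C5(c6ccc(OCc7ccccc7)c(OC)c6)SCCCS5 | intermediate
8 | benzylic cation from 7 (carbinol carbon ionised), as its trifluoroacetate | CC(C)[C@@H]1CC[C@@H](C)C[C@H]1O[C@@H]2OC(=O)[C@H]([CH+]c3cc(OC)c(OCc4ccccc4)c(OC)c3)[C@H]2C5(c6ccc(OCc7ccccc7)c(OC)c6)SCCCS5.[O-]C(=O)C(F)(F)F | intermediate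
9 | (3'R,3a'R,9'S,9a'R)-7'-(benzyloxy)-9'-[4-(benzyloxy)-3,5-dimethoxyphenyl]-6'-methoxy-3'-[(1R,2S,5R)-menthyloxy]-3a',9',9a'-trihydro-3'H-spiro[1,3-dithiane-2,4'-naphtho[2,3-c]furan]-1'-one (all-trans at the aryl, carbonyl and acetal-bearing ring carbons) | COc1cc2c(cc1OCc3ccccc3)[C@H](c3cc(OC)c(OCc4ccccc4)c(OC)c3)[C@H]3C(=O)O[C@@H](O[C@@H]4C[C@H](C)CC[C@H]4C(C)C)[C@@H]3C25SCCCS5 | intermediate
10 | [(2'R,3'R,4'S)-6'-(benzyloxy)-4'-[4-(benzyloxy)-3,5-dimethoxyphenyl]-7'-methoxy-3',4'-dihydro-2'H-spiro[1,3-dithiane-2,1'-naphthalene]-2',3'-diyl]dimethanol | COc1cc2c(cc1OCc3ccccc3)[C@H](c3cc(OC)c(OCc4ccccc4)c(OC)c3)[C@@H](CO)[C@H](CO)C25SCCCS5 | intermediate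
11 | [(2'R,3'R,4'S)-6'-(benzyloxy)-4'-[4-(benzyloxy)-3,5-dimethoxyphenyl]-7'-methoxy-3',4'-dihydro-2'H-spiro[1,3-dithiane-2,1'-naphthalene]-2',3'-diyl]dimethanediyl diacetate | COc1cc2c(cc1OCc3ccccc3)[C@H](c3cc(OC)c(OCc4ccccc4)c(OC)c3)[C@@H](COC(C)=O)[C@H](COC(C)=O)C25SCCCS5 | intermediate
12 | [(1S,2R,3R)-7-hydroxy-1-(4-hydroxy-3,5-dimethoxyphenyl)-6-methoxy-1,2,3,4-tetrahydronaphthalene-2,3-diyl]dimethanediyl diacetate | COc1cc2c(cc1O)[C@H](c1cc(OC)c(O)c(OC)c1)[C@@H](COC(C)=O)[C@H](COC(C)=O)C2 | target

**Step count.** Total: 6 steps. Longest linear sequence: 6 steps (1 → 2 → 7 → 9 → 10 → 11 → 12).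

**Steps most likely to fail**

1. Step 3 (key ring closure). The cation may be intercepted by a dithiane sulfur (five-membered sulfonium formation), may lose the C2 proton by E1 elimination, or the hindered syringyl benzyl ether may be cleaved by the acid. Fallback, setting out from 7 and coming back at 12: sulfur is removed before the ring closure. Radical desulfurisation of 7 (Bu3SnH, AIBN, toluene, 100 °C) should give the sulfur-free hydroxybenzyl lactone acetal F1. The same TFA-mediated stereoconvergent Friedel–Crafts closure, now on a substrate without sulfur, should give the aryltetralin lactone menthyl acetal F2. LiAlH4 reduction should give the dibenzyl diol F3, Ac2O/pyridine the dibenzyl diacetate F4, and hydrogenolysis (H2, Pd/C, EtOAc) should remove both benzyl ethers to reach 12.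

2. Step 2 (tandem conjugate addition–aldol). Capture of the hindered enolate by the aldehyde is reversible, so retro-aldol on warming or incomplete trapping may leave only the protonated Michael adduct. Fallback, setting out from 2 and 3 (through enolate 6) and coming back at 7: the reversible aldol is replaced by irreversible acylation followed by reduction. Enolate 6 is quenched at −78 °C with 4-(benzyloxy)-3,5-dimethoxybenzoyl chloride to give the trans β-keto lactone F5. Its aryl ketone is then reduced with NaBH4 (THF/MeOH, −20 °C) to 7; any epimer ratio at the carbinol is acceptable because step 3 is stereoconvergent.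

3. Step 6 (one-operation desulfurisation and debenzylation). The sulfided nickel surface may stall hydrogenolysis of the benzyl ethers, and forcing conditions may cause acetate loss by transesterification on residual base. Fallback, setting out from 11 and coming back at 12: the two tasks are decoupled and debenzylation is done non-reductively. BCl3 with pentamethylbenzene (CH2Cl2, −78 °C) should cleave both aryl benzyl ethers to give the bisphenol dithiane diacetate F6. A short, mild desulfurisation (neutral Raney Ni, THF, rt) should then give 12.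

**Further compounds**

F1 | step 3 | (3S,4R,5R)-3-{[4-(benzyloxy)-3,5-dimethoxyphenyl](hydroxy)methyl}-4-[4-(benzyloxy)-3-methoxybenzyl]-5-[(1R,2S,5R)-menthyloxy]dihydrofuran-2(3H)-one, both carbinol epimers | CC(C)[C@@H]1CC[C@@H](C)C[C@H]1O[C@@H]2OC(=O)[C@H](C(O)c3cc(OC)c(OCc4ccccc4)c(OC)c3)[C@H]2Cc5ccc(OCc6ccccc6)c(OC)c5
F2 | step 3 | (3R,3aR,9S,9aR)-7-(benzyloxy)-9-[4-(benzyloxy)-3,5-dimethoxyphenyl]-6-methoxy-3-[(1R,2S,5R)-menthyloxy]-3a,4,9,9a-tetrahydronaphtho[2,3-c]furan-1(3H)-one | COc1cc2c(cc1OCc3ccccc3)[C@H](c3cc(OC)c(OCc4ccccc4)c(OC)c3)[C@H]3C(=O)O[C@@H](O[C@@H]4C[C@H](C)CC[C@H]4C(C)C)[C@@H]3C2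
F3 | step 3 | [(1S,2R,3R)-7-(benzyloxy)-1-[4-(benzyloxy)-3,5-dimethoxyphenyl]-6-methoxy-1,2,3,4-tetrahydronaphthalene-2,3-diyl]dimethanol | COc1cc2c(cc1OCc3ccccc3)[C@H](c3cc(OC)c(OCc4ccccc4)c(OC)c3)[C@@H](CO)[C@H](CO)C2
F4 | step 3 | [(1S,2R,3R)-7-(benzyloxy)-1-[4-(benzyloxy)-3,5-dimethoxyphenyl]-6-methoxy-1,2,3,4-tetrahydronaphthalene-2,3-diyl]dimethanediyl diacetate | COc1cc2c(cc1OCc3ccccc3)[C@H](c3cc(OC)c(OCc4ccccc4)c(OC)c3)[C@@H](COC(C)=O)[C@H](COC(C)=O)C2
F5 | step 2 | (3S,4R,5R)-3-[4-(benzyloxy)-3,5-dimethoxybenzoyl]-4-{2-[4-(benzyloxy)-3-methoxyphenyl]-1,3-dithian-2-yl}-5-[(1R,2S,5R)-menthyloxy]dihydrofuran-2(3H)-one | CC(C)[C@@H]1CC[C@@H](C)C[C@H]1O[C@@H]2OC(=O)[C@H](C(=O)c3cc(OC)c(OCc4ccccc4)c(OC)c3)[C@H]2C5(c6ccc(OCc7ccccc7)c(OC)c6)SCCCS5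
F6 | step 6 | [(2'R,3'R,4'S)-6'-hydroxy-4'-(4-hydroxy-3,5-dimethoxyphenyl)-7'-methoxy-3',4'-dihydro-2'H-spiro[1,3-dithiane-2,1'-naphthalene]-2',3'-diyl]dimethanediyl diacetate | COc1cc2c(cc1O)[C@H](c3cc(OC)c(O)c(OC)c3)[C@@H](COC(C)=O)[C@H](COC(C)=O)C24SCCCS4
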